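**Plan**

1. Numbering of the target naphthalene: C1 carries the 3,4-dimethoxyphenyl ring (ring C), C2 OH, C3 CHO, C4 H, C7 OH, C8 OMe; ring A is C1–C4 with C4a and C8a, ring B is C4a–C8a. The feature used is that C3 and its exocyclic carbon sit as one two-carbon unit between the oxygen-bearing C2 and the unsubstituted benzylic C4, which is what a diazoacetate carbon delivers when it inserts between a ketone carbonyl and its CH2 neighbour.
2. Retrosynthesis: the C7 hydroxyl is masked as an isopropyl ether and the formyl group is traced back to an ethyl ester; ring A is taken back to a 3-oxo-tetralin-2-carboxylate, and cutting C2–C3 and C3–C4 contracts it to a 1-aryl-2-indanone plus ethyl diazoacetate.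
3. The 2-indanone comes from a 3-arylindene by epoxide rearrangement; the indene is cut at the C1–aryl bond into a 1-indanone and an aryl Grignard reagent, and the indanone at its acyl–arene bond into a hydrocinnamic acid.
4. Forward: ring B is bought with dihydroferulic acid; the five-membered ring closes by a Friedel–Crafts acylation steered by a removable bromine; ring C is joined by Grignard addition; the five-membered ring is then enlarged to ring A and aromatised; ester to aldehyde and deprotection finish.
5. Stereochemistry: the target has no stereocentre; the sp3 centres met on the way are racemic or mixtures and all vanish on aromatisation.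

Key step: step 7

Assumption: rotation about the C1–aryl bond is taken to be fast at room temperature (ring C has no ortho substituent), so the target is treated as achiral.

**Route**

Step 1
Reactants: 1 3-(4-hydroxy-3-methoxyphenyl)propanoic acid; 2 2-bromopropane
Product: 4 3-[3-methoxy-4-(propan-2-yloxy)phenyl]propanoic acid, via isopropyl ester 3 (not isolated)
Conditions: 2-bromopropane (excess), K2CO3, DMF, 70 °C; then NaOH, H2O/MeOH, 60 °C; HCl (aq) to pH 2
Reagents that add atoms: 2-bromopropane (2), CC(C)Br; sodium hydroxide, [Na+].[OH-]
Why: Williamson etherification of the phenoxide in DMF (the carboxylate is alkylated as well) followed by saponification of the isopropyl ester in the same flask should give the ether acid, with no stereocentre involved.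

Step 2
Reactants: 4 3-[3-methoxy-4-(propan-2-yloxy)phenyl]propanoic acid
Product: 5 3-[2-bromo-5-methoxy-4-(propan-2-yloxy)phenyl]propanoic acid
Conditions: NBS, MeCN, 0 °C to rt
Reagents that add atoms: N-bromosuccinimide, O=C1CCC(=O)N1Br
Why: Electrophilic aromatic bromination should go to the position para to the methoxy group, the most activated free site because the position para to the isopropoxy group holds the side chain, and the bromine then blocks that site for the ring closure.

Step 3
Reactants: 5 3-[2-bromo-5-methoxy-4-(propan-2-yloxy)phenyl]propanoic acid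
Product: 7 4-bromo-7-methoxy-6-(propan-2-yloxy)-2,3-dihydro-1H-inden-1-one, via acid chloride 6 (not isolated)
Conditions: (COCl)2, DMF (cat.), CH2Cl2, rt; evaporate; SnCl4, CH2Cl2, −20 to 0 °C
Reagents that add atoms: none
Why: In this intramolecular Friedel–Crafts acylation the acylium ion can only close onto the one free position ortho to the side chain, which lies next to the methoxy group and is activated by it, and SnCl4 at low temperature is chosen because it should spare the secondary alkyl aryl ether.

Step 4
Reactants: 7 4-bromo-7-methoxy-6-(propan-2-yloxy)-2,3-dihydro-1H-inden-1-one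
Product: 8 7-methoxy-6-(propan-2-yloxy)-2,3-dihydro-1H-inden-1-one
Conditions: H2 (1 atm), 10% Pd/C, NaOAc, MeOH/EtOAc, rt
Reagents that add atoms: none
Why: Catalytic hydrodehalogenation of the aryl bromide with acetate as HBr scavenger is expected to be much faster than reduction of the methoxy-conjugated aryl ketone, so the blocking group is removed cleanly.

Step 5
Reactants: 8 7-methoxy-6-(propan-2-yloxy)-2,3-dihydro-1H-inden-1-one; 9 4-bromo-1,2-dimethoxybenzene
Product: 12 3-(3,4-dimethoxyphenyl)-4-methoxy-5-(propan-2-yloxy)-1H-indene, via aryl Grignard reagent 10 (not isolated), via tertiary indanol 11 (not isolated)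
Conditions: 9, Mg, THF, reflux; add 8, THF, 0 °C to rt; HCl (aq); crude carbinol, p-TsOH (cat.), toluene, 60 °C
Reagents that add atoms: 4-bromo-1,2-dimethoxybenzene (9, as its Grignard reagent), COc1ccc(Br)cc1OC
Why: Grignard addition to the ketone, helped by chelation of magnesium by the neighbouring methoxy group, gives a doubly benzylic tertiary alcohol that should lose water by acid-catalysed E1 dehydration to the conjugated 3-arylindene, the only alkene its β-hydrogens allow.

Step 6
Reactants: 12 3-(3,4-dimethoxyphenyl)-4-methoxy-5-(propan-2-yloxy)-1H-indene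
Product: 14 1-(3,4-dimethoxyphenyl)-7-methoxy-6-(propan-2-yloxy)-1,3-dihydro-2H-inden-2-one (racemic), via indene oxide 13 (not isolated)
Conditions: dimethyldioxirane, acetone, −20 °C; evaporate; BF3·OEt2 (cat.), CH2Cl2, −40 °C
Reagents that add atoms: dimethyldioxirane, CC1(C)OO1
Why: Neutral epoxidation of the electron-rich alkene followed by Meinwald rearrangement, in which BF3 opens the epoxide at the doubly benzylic carbon and a 1,2-hydride shift places the carbonyl at C2, should give the 2-indanone, whose new aryl-bearing stereocentre is racemic and enolisable.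

Step 7
Reactants: 14 1-(3,4-dimethoxyphenyl)-7-methoxy-6-(propan-2-yloxy)-1,3-dihydro-2H-inden-2-one (racemic); 15 ethyl diazoacetate
Product: 16 ethyl 4-(3,4-dimethoxyphenyl)-5-methoxy-3-oxo-6-(propan-2-yloxy)-1,2,3,4-tetrahydronaphthalene-2-carboxylate (mixture of diastereomers and enol form)
Conditions: ethyl diazoacetate (slow addition), BF3·OEt2, CH2Cl2, −20 to 0 °C
Reagents that add atoms: ethyl diazoacetate (15), CCOC(=O)C=[N+]=[N-]
Why: BF3 activates the ketone of 14 (future C2), the diazo carbon of 15 adds to it to give a boron-bound β-oxido diazonium adduct, and a 1,2-shift of the benzylic methylene (future C4) to the diazonium carbon with loss of N2 places the ester-bearing carbon (future C3) between the carbonyl and that CH2. This is the Lewis acid promoted homologation of ketones with diazoacetic esters, a Tiffeneau–Demjanov-type ring enlargement that is well known for cycloalkanones. Ring A is not closed by a cyclisation: the existing five-membered ring grows to the six-membered ring through this 1,2-alkyl shift, which makes the C2–C3 and C3–C4 bonds. The new ester-bearing centre and the retained aryl-bearing centre are left uncontrolled, since the product should sit largely as the hydrogen-bonded enol and both centres become sp2 in the next step. The step needs the methylene and not the aryl-bearing methine to migrate; diazo ester homologations shift the less substituted α-carbon preferentially, and here the methine is further shielded by its aryl group and the adjacent methoxy group, so the arrangement with the CH2 anti to the departing N2 should be the accessible one. Low temperature and slow addition of 15 are meant to hold back enol-driven self-condensation of the acidic ketone and a second insertion.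

Step 8
Reactants: 16 ethyl 4-(3,4-dimethoxyphenyl)-5-methoxy-3-oxo-6-(propan-2-yloxy)-1,2,3,4-tetrahydronaphthalene-2-carboxylate
Product: 17 ethyl 4-(3,4-dimethoxyphenyl)-3-hydroxy-5-methoxy-6-(propan-2-yloxy)naphthalene-2-carboxylate
Conditions: DDQ (1.05 equiv), toluene, rt
Reagents that add atoms: none
Why: The enol of 16 is a 1,4-dihydronaphthalene, so quinone dehydrogenation by hydride abstraction from a doubly activated benzylic C–H and loss of a proton should aromatise ring A to the hydrogen-bonded 3-hydroxy-2-naphthoate.

Step 9
Reactants: 17 ethyl 4-(3,4-dimethoxyphenyl)-3-hydroxy-5-methoxy-6-(propan-2-yloxy)naphthalene-2-carboxylate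
Product: 18 1-(3,4-dimethoxyphenyl)-3-(hydroxymethyl)-8-methoxy-7-(propan-2-yloxy)naphthalen-2-ol
Conditions: LiAlH4 (excess), THF, 0 °C to rt; aqueous work-up
Reagents that add atoms: none
Why: Hydride reduction of the ester to the primary alcohol is standard for 3-hydroxy-2-naphthoates, provided excess LiAlH4 covers the hydride consumed by the naphthol.

Step 10
Reactants: 18 1-(3,4-dimethoxyphenyl)-3-(hydroxymethyl)-8-methoxy-7-(propan-2-yloxy)naphthalen-2-ol
Product: 19 4-(3,4-dimethoxyphenyl)-3-hydroxy-5-methoxy-6-(propan-2-yloxy)naphthalene-2-carbaldehyde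
Conditions: MnO2 (activated), CH2Cl2, rt
Reagents that add atoms: none
Why: Activated MnO2 oxidises benzylic alcohols selectively to aldehydes, and the resulting ortho-hydroxy aldehyde is held by an internal hydrogen bond and should not be oxidised further.

Step 11
Reactants: 19 4-(3,4-dimethoxyphenyl)-3-hydroxy-5-methoxy-6-(propan-2-yloxy)naphthalene-2-carbaldehyde
Product: 20 vitrofolal B, 4-(3,4-dimethoxyphenyl)-3,6-dihydroxy-5-methoxynaphthalene-2-carbaldehyde
Conditions: BCl3, CH2Cl2, −78 to 0 °C; H2O
Reagents that add atoms: none
Why: Lewis acid dealkylation with BCl3 cleaves the secondary isopropyl aryl ether much faster than the methyl ethers, because the isopropyl–oxygen bond ionises far more readily, so the C7 hydroxyl should be freed selectively.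

**Compound list**

1 | 3-(4-hydroxy-3-methoxyphenyl)propanoic acid | COc1cc(CCC(=O)O)ccc1O | starting material
2 | 2-bromopropane | CC(C)Br | starting material
3 | propan-2-yl 3-[3-methoxy-4-(propan-2-yloxy)phenyl]propanoate (formed in the flask) | COc1cc(CCC(=O)OC(C)C)ccc1OC(C)C | intermediate
4 | 3-[3-methoxy-4-(propan-2-yloxy)phenyl]propanoic acid | COc1cc(CCC(=O)O)ccc1OC(C)C | intermediate
5 | 3-[2-bromo-5-methoxy-4-(propan-2-yloxy)phenyl]propanoic acid | COc1cc(CCC(=O)O)c(Br)cc1OC(C)C | intermediate
6 | 3-[2-bromo-5-methoxy-4-(propan-2-yloxy)phenyl]propanoyl chloride (formed in the flask) | COc1cc(CCC(=O)Cl)c(Br)cc1OC(C)C | intermediate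
7 | 4-bromo-7-methoxy-6-(propan-2-yloxy)-2,3-dihydro-1H-inden-1-one | O=C1CCc2c(Br)cc(OC(C)C)c(OC)c21 | intermediate
8 | 7-methoxy-6-(propan-2-yloxy)-2,3-dihydro-1H-inden-1-one | O=C1CCc2ccc(OC(C)C)c(OC)c21 | intermediate
9 | 4-bromo-1,2-dimethoxybenzene | COc1ccc(Br)cc1OC | starting material
10 | (3,4-dimethoxyphenyl)magnesium bromide (formed in the flask) | COc1ccc([Mg]Br)cc1OC | intermediate
11 | 1-(3,4-dimethoxyphenyl)-7-methoxy-6-(propan-2-yloxy)-2,3-dihydro-1H-inden-1-ol (racemic, formed in the flask) | OC1(c2ccc(OC)c(OC)c2)CCc2ccc(OC(C)C)c(OC)c21 | intermediate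
12 | 3-(3,4-dimethoxyphenyl)-4-methoxy-5-(propan-2-yloxy)-1H-indene | COc1ccc(C2=CCc3ccc(OC(C)C)c(OC)c32)cc1OC | intermediate
13 | 1a-(3,4-dimethoxyphenyl)-2-methoxy-3-(propan-2-yloxy)-6,6a-dihydro-1aH-indeno[1,2-b]oxirene (racemic cis-fused 2,3-epoxide of 12, formed in the flask) | COc1ccc(cc1OC)C12OC1Cc1ccc(OC(C)C)c(OC)c12 | intermediate
14 | 1-(3,4-dimethoxyphenyl)-7-methoxy-6-(propan-2-yloxy)-1,3-dihydro-2H-inden-2-one (racemic) | O=C1Cc2ccc(OC(C)C)c(OC)c2C1c1ccc(OC)c(OC)c1 | intermediate
15 | ethyl diazoacetate | CCOC(=O)C=[N+]=[N-] | starting material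
16 | ethyl 4-(3,4-dimethoxyphenyl)-5-methoxy-3-oxo-6-(propan-2-yloxy)-1,2,3,4-tetrahydronaphthalene-2-carboxylate (mixture of stereoisomers) | CCOC(=O)C1Cc2ccc(OC(C)C)c(OC)c2C(c2ccc(OC)c(OC)c2)C1=O | intermediate
17 | ethyl 4-(3,4-dimethoxyphenyl)-3-hydroxy-5-methoxy-6-(propan-2-yloxy)naphthalene-2-carboxylate | CCOC(=O)c1cc2ccc(OC(C)C)c(OC)c2c(-c2ccc(OC)c(OC)c2)c1O | intermediate
18 | 1-(3,4-dimethoxyphenyl)-3-(hydroxymethyl)-8-methoxy-7-(propan-2-yloxy)naphthalen-2-ol | OCc1cc2ccc(OC(C)C)c(OC)c2c(-c2ccc(OC)c(OC)c2)c1O | intermediate
19 | 4-(3,4-dimethoxyphenyl)-3-hydroxy-5-methoxy-6-(propan-2-yloxy)naphthalene-2-carbaldehyde | O=Cc1cc2ccc(OC(C)C)c(OC)c2c(-c2ccc(OC)c(OC)c2)c1O | intermediate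
20 | vitrofolal B, 4-(3,4-dimethoxyphenyl)-3,6-dihydroxy-5-methoxynaphthalene-2-carbaldehyde | COc1ccc(-c2c(O)c(C=O)cc3ccc(O)c(OC)c23)cc1OC | target

**Count and risks**

Total step count: 11. Longest linear sequence: 11 steps (1 to 20); 9 and 15 enter as purchased materials.

Steps most likely to fail:

Step 7. The aryl-bearing methine may migrate in competition with the methylene, which would place the ester next to the aryl-bearing carbon, or the acidic ketone may enolise and condense with itself before the diazo ester adds. The fallback fixes the ring A carbonyl and both of its α-carbons before the ester is introduced. It sets out from 8: Wittig methylenation (Ph3PCH3Br, KOtBu, THF) should give 7-methoxy-1-methylidene-6-(propan-2-yloxy)-2,3-dihydro-1H-indene F1. Oxidative ring enlargement with PhI(OH)OTs in aqueous MeOH, in which the electron-rich aryl carbon migrates, should give 8-methoxy-7-(propan-2-yloxy)-3,4-dihydronaphthalen-2(1H)-one F2. Palladium-catalysed α-arylation with 9 (Pd(OAc)2, P(t-Bu)3, NaOtBu, toluene, 80 °C) at the doubly activated C1 should give 1-(3,4-dimethoxyphenyl)-8-methoxy-7-(propan-2-yloxy)-3,4-dihydronaphthalen-2(1H)-one F3. Ethoxycarbonylation under equilibrating conditions (NaH, diethyl carbonate, THF, reflux) then acylates C3, because acylation at the tertiary C1 is reversible while the C3 product is held as its enolate, and the route is rejoined at 16.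

Step 3. The isopropyl ether may be lost to the Lewis acid and the hydrogen chloride formed, or ring closure at the crowded position between side chain and methoxy group may be slow. The fallback runs the acylation on the free phenol under Brønsted acid and installs the isopropyl group afterwards. It sets out from 5: BCl3 in CH2Cl2 removes the isopropyl group cleanly as the alkyl chloride to give 3-(2-bromo-4-hydroxy-5-methoxyphenyl)propanoic acid F4. This acid has no acid-labile group and should cyclise in P2O5/MeSO3H at 60 °C to 4-bromo-6-hydroxy-7-methoxy-2,3-dihydro-1H-inden-1-one F5. Alkylation with 2 (K2CO3, DMF, 70 °C) returns to 7.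

Step 5. The basic aryl Grignard reagent may deprotonate the ketone instead of adding to the carbonyl, which is flanked by the methoxy group. The fallback turns that enolisation into the productive step and forms the aryl–carbon bond by cross-coupling. It sets out from 8: KN(SiMe3)2 and PhNTf2 in THF at −78 °C should give 4-methoxy-5-(propan-2-yloxy)-1H-inden-3-yl trifluoromethanesulfonate F6. Suzuki coupling with purchased (3,4-dimethoxyphenyl)boronic acid (Pd(PPh3)4, K2CO3, DME/H2O, 80 °C) gives the indene directly and rejoins the route at 12.

Further compounds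
F1 | step 7 | 7-methoxy-1-methylidene-6-(propan-2-yloxy)-2,3-dihydro-1H-indene | C=C1CCc2ccc(OC(C)C)c(OC)c21
F2 | step 7 | 8-methoxy-7-(propan-2-yloxy)-3,4-dihydronaphthalen-2(1H)-one | O=C1CCc2ccc(OC(C)C)c(OC)c2C1
F3 | step 7 | 1-(3,4-dimethoxyphenyl)-8-methoxy-7-(propan-2-yloxy)-3,4-dihydronaphthalen-2(1H)-one (racemic) | O=C1CCc2ccc(OC(C)C)c(OC)c2C1c1ccc(OC)c(OC)c1
F4 | step 3 | 3-(2-bromo-4-hydroxy-5-methoxyphenyl)propanoic acid | COc1cc(CCC(=O)O)c(Br)cc1O
F5 | step 3 | 4-bromo-6-hydroxy-7-methoxy-2,3-dihydro-1H-inden-1-one | COc1c(O)cc(Br)c2CCC(=O)c12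
F6 | step 5 | 4-methoxy-5-(propan-2-yloxy)-1H-inden-3-yl trifluoromethanesulfonate | COc1c(OC(C)C)ccc2CC=C(OS(=O)(=O)C(F)(F)F)c12
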